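**Retrosynthetic overview**

1. Feature: in the seven-membered carbocycle (C1 = C(OH) carrying the crotonoyl group, carbonyl CK; C2 = CHMe; C3 = CHOH; C4 = CH2; C5 = ring-fusion CH; C6 = CH–O of the lactone; C7 = CH–O isobutyrate; lactone C11 = CHMe, C12 = C=O, C13 = Me) the tertiary carbinol C1 lies between the C7 oxygen and the CK carbonyl, which is the retron of an α-ketol 1,2-shift; β is the face carrying the C5–C11 bond.
2. Endgame: C3 desilylation ⇐ C7 isobutyrylation ⇐ hydroxyl-directed reduction of the C7 ketone of the ring-enlarged α-ketol.
3. Key disconnection C1–C2: the seven-membered ketol comes from a cyclohexanol (ring C7, C2–C6) bearing the exocyclic ene-dione C7–C1(=O)–CK(=O)–CH=CH–CH3 by shift of the ring bond C7–C2 to C1; the ene-dione comes from the C7 ketone by acetylide addition, alkyne oxidation and β-elimination.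
4. The C7 ketone comes from (R)-carvone: isopropenyl → acrylic acid, C6–O lactone closure through the α'-iodide, convex-face hydrogenation (C11), then 1,2-reduction, hydroboration (C2, C3), silylation and re-oxidation.
5. Ring order: six-membered carbocycle (chiral pool), then the cis-fused γ-lactone, then the seven-membered ring by enlargement of the six-membered one.

Key step: step 14

Remark: the atom labels and the α/β convention of the overview are used for all intermediates; the (S)-alkynol of step 10 is chosen only so that the intermediates are single diastereomers, since its carbinol centre is destroyed in step 13.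

**Route**

Step 1
Reactants: 1 (R)-carvone
Product: 2 (5R)-5-(3-chloroprop-1-en-2-yl)-2-methylcyclohex-2-en-1-one (10-chlorocarvone)
Conditions: Ca(OCl)2, CO2 (dry ice), CH2Cl2/H2O, 0 °C
Reagents that add atoms: calcium hypochlorite, [Ca+2].[O-]Cl.[O-]Cl
Why: Ene-type allylic chlorination by HOCl formed in situ should attack only the electron-rich 1,1-disubstituted isopropenyl alkene (the enone alkene is deactivated), with hydrogen loss from the methyl group giving the transposed allylic chloride and leaving the C5 stereocentre untouched.

Step 2
Reactants: 2 10-chlorocarvone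
Product: 3 2-[(1R)-4-methyl-5-oxocyclohex-3-en-1-yl]prop-2-enal
Conditions: NMO (3 equiv), NaI (0.2 equiv), MeCN, rt
Reagents that add atoms: 4-methylmorpholine N-oxide, C[N+]1([O-])CCOCC1
Why: Kornblum-type oxidation, in which iodide-assisted SN2 displacement of the primary allylic chloride by the N-oxide oxygen and base-induced fragmentation of the alkoxyammonium salt should give the 2-substituted acrolein without touching the enone.

Step 3
Reactants: 3 enal
Product: 4 2-[(1R)-4-methyl-5-oxocyclohex-3-en-1-yl]prop-2-enoic acid
Conditions: NaClO2, NaH2PO4, 2-methylbut-2-ene, t-BuOH/H2O, 0 °C → rt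
Reagents that add atoms: sodium chlorite, [Na+].[O-]Cl=O
Why: Pinnick oxidation should convert the enal into the acrylic acid under buffered conditions in which the enone, the conjugated alkene and C5 are inert, 2-methylbut-2-ene trapping the HOCl.

Step 4
Reactants: 4 acrylic acid
Product: 6 cis-fused enone α-methylene γ-lactone (C7 ketone; C2=C3 alkene; C6–O and C5–C11 bonds both β), via 6-iodo keto acid 5 (not isolated)
Conditions: LDA (2.2 equiv), THF, −78 °C; I2 (1.05 equiv), −78 °C; then DMF, −78 °C → rt
Reagents that add atoms: none
Why: After carboxylate formation, kinetic α'-deprotonation of the carvone-type enone gives the cross-conjugated dienolate, which should be iodinated at C6 anti to the C5 side chain, and intramolecular SN2 O-alkylation of the carboxylate by the α-iodo ketone (5-exo-tet, inversion) then places C6–O on the β face, which is the cis-fused lactone, while any cis iodide can epimerise through the enol into the same channel.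

Step 5
Reactants: 6 enone α-methylene lactone
Product: 7 cis-fused enone α-methyl γ-lactone (C11 methyl on the concave face; H11 cis to H5; C11 R)
Conditions: H2 (1 atm), RhCl(PPh3)3 (5 mol%), benzene/EtOH, rt
Reagents that add atoms: none
Why: Homogeneous hydrogenation with RhCl(PPh3)3 should reduce the 1,1-disubstituted exocyclic alkene and spare the trisubstituted enone alkene, hydrogen reaching C11 from the convex face of the cis-fused bicycle (the face of H5 and H6) so that the C11 methyl ends on the concave side as in the target.

Step 6
Reactants: 7 enone α-methyl lactone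
Product: 8 allylic alcohol (C7–OH β; cis to C6–O)
Conditions: NaBH4, CeCl3·7H2O, MeOH, −78 °C
Reagents that add atoms: none
Why: Luche reduction should give clean 1,2-reduction of the enone without touching the lactone, hydride adding to C7 from the convex α face anti to the C6 oxygen, so that the hydroxyl is β (this centre is erased in step 9 and serves only to steer steps 7 and 8).

Step 7
Reactants: 8 allylic alcohol
Product: 10 diol (C3–OH α; C2–Me β; C7–OH β), via C3 alkylborane 9 (not isolated)
Conditions: BH3·THF (3 equiv), THF, 0 °C; then NaBO3·4H2O, THF/H2O, rt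
Reagents that add atoms: sodium perborate (NaBO3·4H2O, drawn as its hydroperoxyborate), [Na+].OO[B-](O)(O)O
Why: Hydroboration–oxidation adds H and B syn across C2=C3 with boron on the less substituted C3 and from the α face, opposite both the allylic C7 oxygen and the β-fused lactone, so that after oxidation with retention C3–OH is α and the C2 methyl is β (trans), the lactone being expected to survive short exposure to borane at 0 °C and the mild perborate work-up.

Step 8
Reactants: 10 diol
Product: 11 C3 tert-butyldimethylsilyl ether (C7–OH free)
Conditions: TBSCl (1.1 equiv), imidazole, DMF, 0 °C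
Reagents that add atoms: tert-butyldimethylsilyl chloride, CC(C)(C)[Si](C)(C)Cl
Why: Silylation should discriminate the two secondary alcohols on steric grounds, the C3 hydroxyl being flanked by a methylene whereas the C7 hydroxyl is flanked cis by the C2 methyl and the C6 acyloxy group.

Step 9
Reactants: 11 mono-silyl ether
Product: 12 cyclohexanone (C7=O; C2–Me β; C3–OTBS α; cis lactone with C6–O β; C11 R)
Conditions: Dess–Martin periodinane, CH2Cl2, 0 °C → rt
Reagents that add atoms: none
Why: Dess–Martin oxidation of the hindered C7 alcohol runs under near-neutral, non-enolising conditions and should give the ketone without epimerising C2 or C6 and without β-elimination of the silyloxy group.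

Step 10
Reactants: 13 (S)-pent-4-yn-2-ol
Product: 14 (S)-pent-4-yn-2-yl pivalate
Conditions: t-BuCOCl, pyridine, DMAP (cat.), CH2Cl2, 0 °C → rt
Reagents that add atoms: pivaloyl chloride, CC(C)(C)C(Cl)=O
Why: DMAP-catalysed acylation of a secondary alcohol gives a pivalate that has no α-hydrogens, tolerates the acetylide chemistry of step 11 and later serves as the leaving group of the β-elimination.

Step 11
Reactants: 12 cyclohexanone; 14 (S)-pent-4-yn-2-yl pivalate
Product: 17 tertiary propargylic alcohol (C7–OH β; C7–C≡C–CH2–CH(OPiv)CH3 α), via lithium acetylide 15 (not isolated), via dichlorocerium acetylide 16 (not isolated)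
Conditions: 14, LDA (1.05 equiv), THF, −78 °C; CeCl3 (anhydrous), −78 °C; then 12, −78 °C; aq NH4Cl
Reagents that add atoms: none
Why: 1,2-Addition of an organocerium acetylide, which is nucleophilic but barely basic and so should avoid enolisation of the α-acyloxy ketone and loss of the β-silyloxy group, with the slender nucleophile entering from the α face because the C2 methyl, the C6 oxygen and the lactone ring all lie on the β face.

Step 12
Reactants: 17 propargylic alcohol
Product: 18 1,2-diketone pivalate (C7–C1(=O)–CK(=O)–CH2–CH(OPiv)CH3)
Conditions: RuO2·xH2O (5 mol%), NaIO4 (2.5 equiv), EtOAc/MeCN/H2O, 0 °C, short reaction time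
Reagents that add atoms: sodium periodate, [Na+].[O-]I(=O)(=O)=O
Why: RuO4-catalysed oxidation of an internal alkyne to the 1,2-diketone (RuO4 regenerated by periodate) is applied while no alkene is present, and cold, brief exposure should spare the tertiary ketol, the silyl ether, the pivalate and the lactone.

Step 13
Reactants: 18 diketone pivalate
Product: 19 cyclohexanol ene-dione (C7–OH β; C7–C1(=O)–CK(=O)–CH=CH–CH3 with E alkene on the α face)
Conditions: DBU (1.2 equiv), CH2Cl2, −20 → 0 °C
Reagents that add atoms: none
Why: E1cB elimination, in which the acidic methylene next to the diketone is deprotonated and pivalate is expelled, should give the conjugated (E)-enone under conditions too mild to ionise the tertiary hydroxyl.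

Step 14
Reactants: 19 cyclohexanol ene-dione
Product: 20 ring-enlarged ketol (seven-membered ring C1–C7; C7=O; C1–OH β; C1 crotonoyl α)
Conditions: Zn(OTf)2 (30 mol%), 4 Å MS, ClCH2CH2Cl, 60 °C
Reagents that add atoms: none
Why: Proposed new method: divalent zinc is expected to bridge the C7 hydroxyl oxygen and the C1 carbonyl oxygen in a five-membered chelate, which polarises C1=O and holds the two C–O bonds syn-periplanar while the C7–C2 σ bond shifts suprafacially to C1 and the C7 carbinol becomes the ring ketone. The closest known reaction type is the Lewis-acid-promoted α-ketol (acyloin) ring expansion of 1-acylcycloalkanols, familiar for strained cyclobutanols and for D-ring homologation of 17-hydroxy-20-keto steroids, but not for a cyclohexanol carrying an ene-dione. The seven-membered ring is closed by this 1,2-alkyl shift, that is by insertion of C1 between C7 and C2, and not by an end-to-end cyclisation, and C1–C2 is the only skeletal bond formed. The new C1 stereocentre is controlled by the C7 configuration through the chelate: with the C7 hydroxyl β and the dione chain on the less substituted α side, C2 attacks the C1 carbonyl face that leaves the new hydroxyl β (cis to the C2 methyl) and the crotonoyl group α, and C2 migrates with retention. The step needs migration of C2 in preference to C6, which the electron-poor, acyloxy-bearing C6 should secure, and a forward driving force, which is expected from loss of the vicinal dicarbonyl repulsion.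

Step 15
Reactants: 20 ring-enlarged ketol
Product: 21 trans diol (C7–OH α; C1–OH β)
Conditions: Me4NBH(OAc)3 (3 equiv), MeCN/AcOH (1:1), −30 °C
Reagents that add atoms: none
Why: Hydroxyl-directed triacetoxyborohydride reduction, in which acetate exchange at the C1 hydroxyl and intramolecular hydride delivery to the adjacent, more electrophilic saturated C7 ketone from the β face should give the α alcohol at C7, the conjugated CK carbonyl, the lactone and the silyl ether being left alone.

Step 16
Reactants: 21 trans diol; 22 isobutyryl chloride
Product: 23 C7 isobutyrate (C3–OTBS retained)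
Conditions: pyridine, DMAP (cat.), CH2Cl2, 0 °C → rt
Reagents that add atoms: none
Why: DMAP-catalysed acylation should esterify the secondary C7 hydroxyl while the tertiary C1 hydroxyl on the fully substituted carbon does not react.

Step 17
Reactants: 23 C7 isobutyrate
Product: 24 CNP0268641.1
Conditions: HF·pyridine, pyridine/THF, 0 °C → rt
Reagents that add atoms: none
Why: Fluoride-mediated cleavage of the secondary silyl ether with buffered HF·pyridine should leave the two esters, the enone and the tertiary ketol intact.

**Compound list**

1 | (R)-carvone, (5R)-2-methyl-5-(prop-1-en-2-yl)cyclohex-2-en-1-one | CC1=CC[C@@H](C(C)=C)CC1=O | starting material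
2 | (5R)-5-(3-chloroprop-1-en-2-yl)-2-methylcyclohex-2-en-1-one | CC1=CC[C@@H](C(CCl)=C)CC1=O | intermediate
3 | 2-[(1R)-4-methyl-5-oxocyclohex-3-en-1-yl]prop-2-enal | CC1=CC[C@@H](C(C=O)=C)CC1=O | intermediate
4 | 2-[(1R)-4-methyl-5-oxocyclohex-3-en-1-yl]prop-2-enoic acid | CC1=CC[C@@H](C(=C)C(=O)O)CC1=O | intermediate
5 | 6-iodo keto acid, iodine α at C6 and trans to the C5 side chain (not isolated) | CC1=CC[C@@H](C(=C)C(=O)O)[C@H](I)C1=O | intermediate
6 | cis-fused enone α-methylene γ-lactone, C6–O and C5–C11 both β | CC1=CC[C@@H]2[C@@H](OC(=O)C2=C)C1=O | intermediate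
7 | cis-fused enone α-methyl γ-lactone, C11 R | CC1=CC[C@@H]2[C@@H](OC(=O)[C@@H]2C)C1=O | intermediate
8 | allylic alcohol, C7–OH β | CC1=CC[C@@H]2[C@@H](OC(=O)[C@@H]2C)[C@H]1O | intermediate
9 | C3 alkylborane, BH2 α at C3, C7–O–BH2 (not isolated) | C[C@H]1[C@H](B)C[C@@H]2[C@@H](OC(=O)[C@@H]2C)[C@H]1OB | intermediate
10 | diol, C3–OH α, C2–Me β, C7–OH β | C[C@H]1[C@H](O)C[C@@H]2[C@@H](OC(=O)[C@@H]2C)[C@H]1O | intermediate
11 | C3 TBS ether of 10 | C[C@H]1[C@H](O[Si](C)(C)C(C)(C)C)C[C@@H]2[C@@H](OC(=O)[C@@H]2C)[C@H]1O | intermediate
12 | cyclohexanone, C7=O, C2–Me β, C3–OTBS α, cis lactone | C[C@H]1[C@H](O[Si](C)(C)C(C)(C)C)C[C@@H]2[C@@H](OC(=O)[C@@H]2C)C1=O | intermediate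
13 | (S)-pent-4-yn-2-ol | C[C@H](O)CC#C | starting material
14 | (S)-pent-4-yn-2-yl pivalate | C[C@H](OC(=O)C(C)(C)C)CC#C | intermediate
15 | lithium acetylide of 14 (not isolated) | C[C@H](OC(=O)C(C)(C)C)CC#C[Li] | intermediate
16 | dichlorocerium acetylide of 14 (not isolated) | C[C@H](OC(=O)C(C)(C)C)CC#C[Ce](Cl)Cl | intermediate
17 | tertiary propargylic alcohol, C7–OH β, alkynyl α | C[C@H](OC(=O)C(C)(C)C)CC#C[C@]1(O)[C@@H](C)[C@H](O[Si](C)(C)C(C)(C)C)C[C@@H]2[C@H]1OC(=O)[C@@H]2C | intermediate
18 | 1,2-diketone pivalate | C[C@H](OC(=O)C(C)(C)C)CC(=O)C(=O)[C@]1(O)[C@@H](C)[C@H](O[Si](C)(C)C(C)(C)C)C[C@@H]2[C@H]1OC(=O)[C@@H]2C | intermediate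
19 | cyclohexanol ene-dione, key-step precursor | C/C=C/C(=O)C(=O)[C@]1(O)[C@@H](C)[C@H](O[Si](C)(C)C(C)(C)C)C[C@@H]2[C@H]1OC(=O)[C@@H]2C | intermediate
20 | ring-enlarged ketol, key-step product, C7=O, C1–OH β | C/C=C/C(=O)[C@]1(O)[C@@H](C)[C@H](O[Si](C)(C)C(C)(C)C)C[C@@H]2[C@@H](OC(=O)[C@@H]2C)C1=O | intermediate
21 | trans diol, C7–OH α | C/C=C/C(=O)[C@]1(O)[C@@H](C)[C@H](O[Si](C)(C)C(C)(C)C)C[C@@H]2[C@@H](OC(=O)[C@@H]2C)[C@@H]1O | intermediate
22 | isobutyryl chloride | CC(C)C(Cl)=O | starting material
23 | C7 isobutyrate, C3 TBS ether | C/C=C/C(=O)[C@]1(O)[C@@H](C)[C@H](O[Si](C)(C)C(C)(C)C)C[C@@H]2[C@@H](OC(=O)[C@@H]2C)[C@@H]1OC(=O)C(C)C | intermediate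
24 | CNP0268641.1, (1S,2S,3R,5S,6R,7S,11R) in the labels used here | C/C=C/C(=O)[C@]1(O)[C@@H](C)[C@H](O)C[C@@H]2[C@@H](OC(=O)[C@@H]2C)[C@@H]1OC(=O)C(C)C | target

**Step count and risks**

Total step count: 17. Longest linear sequence: 16 steps (steps 1–9 and 11–17, from (R)-carvone); step 10 is a one-step side branch.

Steps most likely to fail:

1. Step 14 (proposed new method). The equilibrium may not favour enlargement of an unstrained six-membered ring, migration of C6 may compete with that of C2, a second acyl shift may move the crotonoyl group from C1 to C7, or Lewis-acid enolisation may epimerise C6 next to the new ketone. The fallback uses known chemistry, sets out from 12 and returns at 20. (E)-Pent-3-en-2-one would be C-trifluoroacetylated (LiHMDS, CF3CO2CH2CF3, THF, −78 °C) to (E)-1,1,1-trifluorohept-5-ene-2,4-dione F1, and deacylative diazo transfer (MsN3, Et3N, H2O, MeCN) would give (E)-1-diazopent-3-en-2-one F2. BF3·OEt2-promoted homologation of ketone 12 with F2 (Tiffeneau–Demjanov-type insertion with loss of nitrogen, C2 migrating rather than the acyloxy-substituted C6) would give the ring-enlarged C1–H β-diketone F3. Hydroxylation of its enol at C1 with dimethyldioxirane would then rejoin the route at 20; the face of that hydroxylation would rest on substrate bias alone, so C1 epimers might need separation.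

2. Step 12. The periodate/RuO4 couple may cleave the tertiary ketol or the freshly formed diketone (returning ketone 12 and acids) instead of stopping at the dione. The fallback sets out from 12 and returns at 19. Ethynylmagnesium bromide with CeCl3 (THF, −78 °C) would give the C7 ethynyl carbinol F4. Sonogashira coupling with (E)-1-bromoprop-1-ene (PdCl2(PPh3)2, CuI, i-Pr2NH, rt) would give the (E)-enyne carbinol F5. Oxidation of the triple bond with catalytic PdCl2 in anhydrous DMSO would deliver 19 directly, with no periodate present and the propenyl group already in place.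

3. Step 15. Chemoselectivity may be lost: hydride may also be delivered to the conjugated CK carbonyl, which is likewise α to the directing hydroxyl and becomes β to the new C7 hydroxyl, or reduction at C7 may occur from the wrong face if delivery is not intramolecular. The fallback sets out from 20 and returns at 21. Both ketones would be reduced on purpose (excess Me4NBH(OAc)3, MeCN/AcOH, −20 °C → rt) to the triol F6, the C7 carbinol still being set by delivery from the C1 hydroxyl. The allylic alcohol alone would then be re-oxidised with MnO2 in CH2Cl2 to return to 21.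

Further compounds
F1 | step 14 | (E)-1,1,1-trifluorohept-5-ene-2,4-dione | C/C=C/C(=O)CC(=O)C(F)(F)F
F2 | step 14 | (E)-1-diazopent-3-en-2-one | C/C=C/C(=O)C=[N+]=[N-]
F3 | step 14 | ring-enlarged C1–H β-diketone (C7=O, crotonoyl on C1, no C1 hydroxyl) | C/C=C/C(=O)C1[C@@H](C)[C@H](O[Si](C)(C)C(C)(C)C)C[C@@H]2[C@@H](OC(=O)[C@@H]2C)C1=O
F4 | step 12 | C7 ethynyl carbinol (C7–OH β) | C#C[C@]1(O)[C@@H](C)[C@H](O[Si](C)(C)C(C)(C)C)C[C@@H]2[C@H]1OC(=O)[C@@H]2C
F5 | step 12 | (E)-enyne carbinol (C7–C≡C–CH=CH–CH3) | C/C=C/C#C[C@]1(O)[C@@H](C)[C@H](O[Si](C)(C)C(C)(C)C)C[C@@H]2[C@H]1OC(=O)[C@@H]2C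
F6 | step 15 | triol (C7–OH α, C1–OH β, allylic CK–OH as epimer mixture) | C/C=C/C(O)[C@]1(O)[C@@H](C)[C@H](O[Si](C)(C)C(C)(C)C)C[C@@H]2[C@@H](OC(=O)[C@@H]2C)[C@@H]1O
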